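**Plan**
- Retrosynthesis: cut first the two equivalent aryl–CH2 bonds, each between the benzylic carbon of a 2,3-dibromo-4,5-dihydroxyphenyl ring (ring A) and C2 of a central 3-bromo-4,5-dihydroxybenzyl ring (ring B); then cut the CH2–O–CH2 ether, which leaves two bromocatechol aldehydes.
- Forward: ring B aldehyde → symmetric dibenzyl ether by reductive homo-etherification → two-directional, biomimetic benzylation of both C2 positions by a lanosol-type para-quinone methide → removal of silyl and acetyl groups.
- Enabling feature: in ring A the C4 hydroxyl is para to the benzylic carbon, so that carbon can become the exocyclic carbon of a para-quinone methide. In ring B, C2 lies para to O5, between C1 (CH2O) and C3 (Br). The twofold symmetry about the ether oxygen lets both bonds form in one operation.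
- Precursor design: the oxygen para to each benzylic carbon is used as a switch. It is a free OH on ring A (ionizes), an acetate on O4 of ring B (the ether cannot ionize), and the O5 positions carry silyl ethers; all helpers leave in the last step.
- Stereochemistry: the target has no stereogenic element, so nothing has to be set.

Key step: step 9

Assumption: the structure has no stereocentre, axis or configurable double bond. It is achiral, so the "single enantiomer" is the compound itself and no stereocontrol is needed.

**Route**

Step 1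
Reactants: 1 3-bromo-4,5-dihydroxybenzaldehyde
Product: 2 3-bromo-4,5-bis(tert-butyldimethylsilyloxy)benzaldehyde
Conditions: TBSCl (2.4 equiv), imidazole, DMAP (cat.), DMF, rt
Reagents that add atoms: tert-butyldimethylsilyl chloride, CC(C)(C)[Si](C)(C)Cl
Why: Phenol silylation with a silyl chloride and imidazole in DMF is general for catechols and leaves the aldehyde and the aryl bromide untouched.

Step 2
Reactants: 2 3-bromo-4,5-bis(tert-butyldimethylsilyloxy)benzaldehyde
Product: 3 3-bromo-4-hydroxy-5-(tert-butyldimethylsilyloxy)benzaldehyde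
Conditions: LiOAc (0.2 equiv), DMF/H2O (50:1), rt
Reagents that add atoms: none
Why: In this acetate-catalysed solvolysis of aryl silyl ethers the Si–O bond with the best-stabilized phenoxide leaving group breaks first, and O4 (para to the formyl group, ortho to bromine) is a far better leaving group than O5 (meta to the formyl group), while the acidic phenol formed protects the remaining silyl ether.

Step 3
Reactants: 3 3-bromo-4-hydroxy-5-(tert-butyldimethylsilyloxy)benzaldehyde
Product: 4 2-bromo-4-formyl-6-(tert-butyldimethylsilyloxy)phenyl acetate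
Conditions: Ac2O, pyridine, DMAP (cat.), CH2Cl2, 0 °C
Reagents that add atoms: acetic anhydride, CC(=O)OC(C)=O
Why: O-acetylation of a phenol with acetic anhydride and pyridine; the silyl group already sits on the less acidic, less hindered O5, its thermodynamic position, so no silyl shift is expected before O4 is capped.

Step 4
Reactants: 4 2-bromo-4-formyl-6-(tert-butyldimethylsilyloxy)phenyl acetate (two molecules)
Product: 6 bis[4-acetoxy-3-bromo-5-(tert-butyldimethylsilyloxy)benzyl] ether, via triethylsilyl benzyl ether 5 (not isolated)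
Conditions: Et3SiH (2.4 equiv), TMSOTf (10 mol %), CH2Cl2, −20 → 0 °C
Reagents that add atoms: triethylsilane, CC[SiH](CC)CC (its silicon stays only in 5; 6 keeps only the hydride hydrogens)
Why: Silyl-triflate-catalysed reductive homo-etherification of an aldehyde with a hydrosilane (hydrosilylation to 5, condensation of 5 with a second aldehyde to an oxocarbenium ion, hydride capture); the para-acetoxy and meta-bromo groups make the benzylic carbon a poor cation precursor, which should prevent over-reduction to the methylarene and keep the new ether intact.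

Step 5
Reactants: 7 5-bromovanillin (3-bromo-4-hydroxy-5-methoxybenzaldehyde)
Product: 8 5,6-dibromovanillin (2,3-dibromo-4-hydroxy-5-methoxybenzaldehyde)
Conditions: Br2 (1.2 equiv), Fe powder (cat.), AcOH, rt
Reagents that add atoms: bromine, BrBr
Why: Electrophilic aromatic bromination of the bromovanillin ring takes the remaining position para to the methoxy group, the established outcome for this substrate class and the same regiochemistry that step 9 relies on.

Step 6
Reactants: 8 5,6-dibromovanillin
Product: 9 2,3-dibromo-4,5-dihydroxybenzaldehyde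
Conditions: BBr3 (2.5 equiv), CH2Cl2, −78 °C → rt; H2O
Reagents that add atoms: none
Why: Boron tribromide cleavage of an aryl methyl ether (the neighbouring phenol gives a cyclic aryl borate that is hydrolysed on work-up) tolerates the aldehyde and the aryl bromides.

Step 7
Reactants: 9 2,3-dibromo-4,5-dihydroxybenzaldehyde
Product: 10 2,3-dibromo-4,5-bis(tert-butyldimethylsilyloxy)benzaldehyde
Conditions: TBSCl (2.5 equiv), imidazole, DMAP (cat.), DMF, rt → 40 °C
Reagents that add atoms: tert-butyldimethylsilyl chloride, CC(C)(C)[Si](C)(C)Cl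
Why: Phenol silylation as in step 1; the hindered O4 between bromine and O5 should still be silylated under these standard conditions.

Step 8
Reactants: 10 2,3-dibromo-4,5-bis(tert-butyldimethylsilyloxy)benzaldehyde
Product: 12 2,3-dibromo-4-hydroxy-5-(tert-butyldimethylsilyloxy)benzyl alcohol, via monosilyl hydroxyaldehyde 11 (not isolated)
Conditions: LiOAc (0.2 equiv), DMF/H2O (50:1), rt; then NaBH4, EtOH, 0 °C; pH 6–7 phosphate work-up at 0 °C
Reagents that add atoms: none
Why: As in step 2 the silyl ether para to the formyl group (O4) is removed selectively by acetate-catalysed solvolysis, and the resulting 4-hydroxybenzaldehyde 11 is reduced in the same flask by sodium borohydride (aldehyde reduction), with a near-neutral work-up so that the para-hydroxybenzyl alcohol does not ionize.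

Step 9
Reactants: 6 bis[4-acetoxy-3-bromo-5-(tert-butyldimethylsilyloxy)benzyl] ether; 12 2,3-dibromo-4-hydroxy-5-(tert-butyldimethylsilyloxy)benzyl alcohol (two molecules, 2.5 equiv used)
Product: 14 bis{4-acetoxy-3-bromo-2-[2,3-dibromo-4-hydroxy-5-(tert-butyldimethylsilyloxy)benzyl]-5-(tert-butyldimethylsilyloxy)benzyl} ether, via mono-benzylated ether 13 (not isolated)
Conditions: TsOH·H2O (10 mol %), HFIP/CH2Cl2 (1:1), 0 °C → rt, slow addition of 12
Reagents that add atoms: none
Why: Acid-assisted loss of water from 12 is possible because its free C4 hydroxyl is para to the benzylic carbon, giving the O-protonated para-quinone methide (4-hydroxybenzyl cation); this is attacked by C2 of a ring B of 6, the position para to the silyloxy group on C5, and proton loss restores the arene, first to 13 and then at the second, equivalent ring to 14. The closest known reaction type is the acid-catalysed Friedel–Crafts benzylation of arenes by para-hydroxybenzyl alcohols through para-quinone methides (novolac-type condensation), run here in HFIP, and it mirrors the presumed biosynthetic coupling of lanosol-type units. No ring is closed and no stereocentre is formed. Chemoselectivity between the two kinds of benzylic C–O bond rests on the para oxygen: the free OH in 12 allows ionization, whereas the acetate on O4 of ring B keeps the dibenzyl ether of 6 from ionizing and makes any oxonium ion formed at the ether oxygen give back only the ring A cation. Regioselectivity rests on C2 being para to the only strongly donating oxygen of ring B, while C6 is ortho to it and shielded by the tert-butyldimethylsilyl group; this is the same position that bromine takes in step 5. Self-condensation of 12 is disfavoured because its only ring CH (C6) is meta to the free hydroxyl, flanked by the silyloxy group and deactivated by two bromines, and any O-alkylation products re-ionize under the conditions.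

Step 10
Reactants: 14 bis{4-acetoxy-3-bromo-2-[2,3-dibromo-4-hydroxy-5-(tert-butyldimethylsilyloxy)benzyl]-5-(tert-butyldimethylsilyloxy)benzyl} ether
Product: 16 bis[3-bromo-2-(2,3-dibromo-4,5-dihydroxybenzyl)-4,5-dihydroxybenzyl] ether (target), via desilylated diacetate 15 (not isolated)
Conditions: HF·pyridine, pyridine, THF, 0 °C → rt; then N2H4·H2O (excess), 0 °C, Ar; buffer to pH 5
Reagents that add atoms: none
Why: Buffered HF·pyridine removes the four aryl silyl ethers while the ether-bearing rings are still acetylated, and hydrazine, an α-effect nucleophile and reducing medium, then cleaves the two activated aryl acetates by hydrazinolysis without touching the dibenzyl ether, the aryl bromides or the oxidation-prone catechols (an acetyl shift between O4 and O5 in 15 would be without consequence, since both end as free hydroxyls).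

**Compound list**

1 | 3-bromo-4,5-dihydroxybenzaldehyde | O=Cc1cc(O)c(O)c(Br)c1 | starting material
2 | 3-bromo-4,5-bis(tert-butyldimethylsilyloxy)benzaldehyde | O=Cc1cc(O[Si](C)(C)C(C)(C)C)c(O[Si](C)(C)C(C)(C)C)c(Br)c1 | intermediate
3 | 3-bromo-4-hydroxy-5-(tert-butyldimethylsilyloxy)benzaldehyde | O=Cc1cc(O[Si](C)(C)C(C)(C)C)c(O)c(Br)c1 | intermediate
4 | 2-bromo-4-formyl-6-(tert-butyldimethylsilyloxy)phenyl acetate | CC(=O)Oc1c(Br)cc(C=O)cc1O[Si](C)(C)C(C)(C)C | intermediate
5 | 2-bromo-6-(tert-butyldimethylsilyloxy)-4-[(triethylsilyloxy)methyl]phenyl acetate | CC(=O)Oc1c(Br)cc(CO[Si](CC)(CC)CC)cc1O[Si](C)(C)C(C)(C)C | intermediate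
6 | bis[4-acetoxy-3-bromo-5-(tert-butyldimethylsilyloxy)benzyl] ether | CC(=O)Oc1c(Br)cc(COCc2cc(Br)c(OC(C)=O)c(O[Si](C)(C)C(C)(C)C)c2)cc1O[Si](C)(C)C(C)(C)C | intermediate
7 | 5-bromovanillin (3-bromo-4-hydroxy-5-methoxybenzaldehyde) | COc1cc(C=O)cc(Br)c1O | starting material
8 | 5,6-dibromovanillin (2,3-dibromo-4-hydroxy-5-methoxybenzaldehyde) | COc1cc(C=O)c(Br)c(Br)c1O | intermediate
9 | 2,3-dibromo-4,5-dihydroxybenzaldehyde | O=Cc1cc(O)c(O)c(Br)c1Br | intermediate
10 | 2,3-dibromo-4,5-bis(tert-butyldimethylsilyloxy)benzaldehyde | O=Cc1cc(O[Si](C)(C)C(C)(C)C)c(O[Si](C)(C)C(C)(C)C)c(Br)c1Br | intermediate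
11 | 2,3-dibromo-4-hydroxy-5-(tert-butyldimethylsilyloxy)benzaldehyde | O=Cc1cc(O[Si](C)(C)C(C)(C)C)c(O)c(Br)c1Br | intermediate
12 | 2,3-dibromo-4-hydroxy-5-(tert-butyldimethylsilyloxy)benzyl alcohol | OCc1cc(O[Si](C)(C)C(C)(C)C)c(O)c(Br)c1Br | intermediate
13 | 2-bromo-4-({[4-acetoxy-3-bromo-5-(tert-butyldimethylsilyloxy)benzyl]oxy}methyl)-3-[2,3-dibromo-4-hydroxy-5-(tert-butyldimethylsilyloxy)benzyl]-6-(tert-butyldimethylsilyloxy)phenyl acetate | CC(C)(C)[Si](C)(C)Oc1cc(Cc2c(COCc3cc(O[Si](C)(C)C(C)(C)C)c(OC(C)=O)c(Br)c3)cc(O[Si](C)(C)C(C)(C)C)c(OC(C)=O)c2Br)c(Br)c(Br)c1O | intermediate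
14 | bis{4-acetoxy-3-bromo-2-[2,3-dibromo-4-hydroxy-5-(tert-butyldimethylsilyloxy)benzyl]-5-(tert-butyldimethylsilyloxy)benzyl} ether | CC(C)(C)[Si](C)(C)Oc1cc(Cc2c(COCc3cc(O[Si](C)(C)C(C)(C)C)c(OC(C)=O)c(Br)c3Cc3cc(O[Si](C)(C)C(C)(C)C)c(O)c(Br)c3Br)cc(O[Si](C)(C)C(C)(C)C)c(OC(C)=O)c2Br)c(Br)c(Br)c1O | intermediate
15 | bis[4-acetoxy-3-bromo-2-(2,3-dibromo-4,5-dihydroxybenzyl)-5-hydroxybenzyl] ether | Oc1cc(Cc2c(COCc3cc(O)c(OC(C)=O)c(Br)c3Cc3cc(O)c(O)c(Br)c3Br)cc(O)c(OC(C)=O)c2Br)c(Br)c(Br)c1O | intermediate
16 | bis[3-bromo-2-(2,3-dibromo-4,5-dihydroxybenzyl)-4,5-dihydroxybenzyl] ether | Oc1cc(Cc2c(COCc3cc(O)c(O)c(Br)c3Cc3cc(O)c(O)c(Br)c3Br)cc(O)c(O)c2Br)c(Br)c(Br)c1O | target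

**Totals**

Total step count: 10. Longest linear sequence: 6 steps (steps 1–4, 9, 10 or steps 5–8, 9, 10).

**Steps most likely to fail**

1. Step 9. The acetate on ring B lowers the nucleophilicity of C2, so attack on the quinone methide may be slow; the electrophile could then be used up by self-condensation, the second benzylation could stay incomplete, or silyl groups could be lost under the acid. The fallback changes to a fully silylated, more nucleophilic core and a Lewis-acid imidate alkylation with a single fluoride end game. It sets out from 2 and 10 and comes back at 16. From 2, the triethylsilane/TMSOTf reductive homo-etherification, passing through 3-bromo-4,5-bis(tert-butyldimethylsilyloxy)benzyl triethylsilyl ether F1, should give bis[3-bromo-4,5-bis(tert-butyldimethylsilyloxy)benzyl] ether F2. From 10, NaBH4 in EtOH at 0 °C should give 2,3-dibromo-4,5-bis(tert-butyldimethylsilyloxy)benzyl alcohol F3, which Cl3CCN with catalytic DBU converts into 2,3-dibromo-4,5-bis(tert-butyldimethylsilyloxy)benzyl trichloroacetimidate F4. F2 and two equivalents of F4 with catalytic TMSOTf in CH2Cl2 at −40 → 0 °C (Friedel–Crafts benzylation with a benzyl trichloroacetimidate) should give, through the mono-benzylated octasilyl-series ether F5, the octakis(tert-butyldimethylsilyl) ether of the target F6. HF·pyridine in THF/pyridine then gives 16. This fallback lacks the acetate switch, so scrambling of the benzylic ether is its own risk.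

2. Step 4. The benzylic C–O bond may be over-reduced to the methylarene, the reaction may stall at the silyl ether, or acetyl or silyl groups may be lost under the Lewis acid. The fallback replaces the reductive coupling by an SN2 etherification. It sets out from 4 and comes back at 6. Half of 4 is reduced chemoselectively (NaBH4, THF/i-PrOH, −30 °C) to 2-bromo-4-(hydroxymethyl)-6-(tert-butyldimethylsilyloxy)phenyl acetate F7. Part of F7 is converted by an Appel reaction (CBr4, PPh3, CH2Cl2, 0 °C) into 2-bromo-4-(bromomethyl)-6-(tert-butyldimethylsilyloxy)phenyl acetate F8. F7 and F8 are joined by a silver(I) oxide-mediated Williamson etherification (Ag2O, CH2Cl2, molecular sieves, rt) to give 6.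

3. Step 8. Both silyl groups may be lost in the one-flask desilylation/reduction, or the para-hydroxybenzyl alcohol may self-condense during work-up. The fallback replaces selective deprotection by direct selective protection and makes no new compound (F0). It sets out from 9 and comes back at 12. Compound 9 is treated with one equivalent of TBSCl and imidazole in DMF at 0 °C → rt, conditions under which the silyl group equilibrates between the catechol oxygens and should settle on the less acidic, less hindered O5; this gives 11, which is now isolated. A separate NaBH4 reduction with a phosphate-buffered work-up then gives 12.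

**Further compounds**

F1 | step 9 | 3-bromo-4,5-bis(tert-butyldimethylsilyloxy)benzyl triethylsilyl ether | CC[Si](CC)(CC)OCc1cc(O[Si](C)(C)C(C)(C)C)c(O[Si](C)(C)C(C)(C)C)c(Br)c1
F2 | step 9 | bis[3-bromo-4,5-bis(tert-butyldimethylsilyloxy)benzyl] ether | CC(C)(C)[Si](C)(C)Oc1cc(COCc2cc(O[Si](C)(C)C(C)(C)C)c(O[Si](C)(C)C(C)(C)C)c(Br)c2)cc(Br)c1O[Si](C)(C)C(C)(C)C
F3 | step 9 | 2,3-dibromo-4,5-bis(tert-butyldimethylsilyloxy)benzyl alcohol | OCc1cc(O[Si](C)(C)C(C)(C)C)c(O[Si](C)(C)C(C)(C)C)c(Br)c1Br
F4 | step 9 | 2,3-dibromo-4,5-bis(tert-butyldimethylsilyloxy)benzyl trichloroacetimidate | N=C(OCc1cc(O[Si](C)(C)C(C)(C)C)c(O[Si](C)(C)C(C)(C)C)c(Br)c1Br)C(Cl)(Cl)Cl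
F5 | step 9 | mono-benzylated octasilyl-series ether: [3-bromo-4,5-bis(tert-butyldimethylsilyloxy)benzyl] {3-bromo-2-[2,3-dibromo-4,5-bis(tert-butyldimethylsilyloxy)benzyl]-4,5-bis(tert-butyldimethylsilyloxy)benzyl} ether | CC(C)(C)[Si](C)(C)Oc1cc(Cc2c(COCc3cc(O[Si](C)(C)C(C)(C)C)c(O[Si](C)(C)C(C)(C)C)c(Br)c3)cc(O[Si](C)(C)C(C)(C)C)c(O[Si](C)(C)C(C)(C)C)c2Br)c(Br)c(Br)c1O[Si](C)(C)C(C)(C)C
F6 | step 9 | bis{3-bromo-2-[2,3-dibromo-4,5-bis(tert-butyldimethylsilyloxy)benzyl]-4,5-bis(tert-butyldimethylsilyloxy)benzyl} ether | CC(C)(C)[Si](C)(C)Oc1cc(Cc2c(COCc3cc(O[Si](C)(C)C(C)(C)C)c(O[Si](C)(C)C(C)(C)C)c(Br)c3Cc3cc(O[Si](C)(C)C(C)(C)C)c(O[Si](C)(C)C(C)(C)C)c(Br)c3Br)cc(O[Si](C)(C)C(C)(C)C)c(O[Si](C)(C)C(C)(C)C)c2Br)c(Br)c(Br)c1O[Si](C)(C)C(C)(C)C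
F7 | step 4 | 2-bromo-4-(hydroxymethyl)-6-(tert-butyldimethylsilyloxy)phenyl acetate | CC(=O)Oc1c(Br)cc(CO)cc1O[Si](C)(C)C(C)(C)C
F8 | step 4 | 2-bromo-4-(bromomethyl)-6-(tert-butyldimethylsilyloxy)phenyl acetate | CC(=O)Oc1c(Br)cc(CBr)cc1O[Si](C)(C)C(C)(C)C
F0 | step 8 | none | none
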